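**Retrosynthetic overview**
1. The strategy rests on C4 of ring C. This carbonyl carbon is bonded only to C4a of ring A and to C3 of the C3=C2–aryl unit, and O1 ties C2 back to C8a. C4 can therefore come from CO, C3/C2 from a terminal arylalkyne, and C4a/O1 from the iodine-bearing carbon and the hydroxyl of a 2-iodophenol.
2. Late disconnections are the two O–Si bonds (5-OH, 7-OH), the O–CH3 bond at C3 and the C3–O bond (lithiation, borylation, oxidation). They lead back to 5,7-bis(triisopropylsilyloxy)-4'-prenyloxyflavone.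
3. The key disconnection cuts C4a–C4, C4–C3 and O1–C2 in one operation, giving 2-iodo-3,5-bis(triisopropylsilyloxy)phenol, CO and 1-ethynyl-4-(prenyloxy)benzene.
4. The iodophenol comes from phloroglucinol (bis-silylation, ortho-iodination). The alkyne comes from 4-hydroxybenzaldehyde (O-prenylation, one-carbon homologation).
5. Ring order: rings A and B are bought, and ring C is the only ring formed.

Key step: step 5

Remark: the target has no stereocentre and neither C2=C3 nor the prenyl alkene is stereogenic, so no stereocontrol is needed; anhydrous phloroglucinol is assumed.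

**Step 1**
Reactants: 1 phloroglucinol
Product: 2 3,5-bis(triisopropylsilyloxy)phenol
Conditions: iPr3SiCl (2.0 equiv), imidazole (4 equiv), DMF, 0 °C → rt; chromatography, with the mono- and tris-ethers recycled
Reagents that add atoms: triisopropylsilyl chloride, CC(C)[Si](Cl)(C(C)C)C(C)C
Why: Imidazole-promoted silyl ether formation; the three hydroxyls are equivalent, so only the degree of silylation has to be controlled, and two equivalents of the bulky chloride should make the bis-ether the main, separable component.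

**Step 2**
Reactants: 2 3,5-bis(triisopropylsilyloxy)phenol
Product: 3 2-iodo-3,5-bis(triisopropylsilyloxy)phenol
Conditions: N-iodosuccinimide (1.0 equiv), CH2Cl2, −20 → 0 °C, dark
Reagents that add atoms: N-iodosuccinimide, O=C1CCC(=O)N1I
Why: Electrophilic aromatic iodination; every ring CH is activated, but C4 lies between two triisopropylsilyloxy groups while C2 (= C6) has the small free hydroxyl as a neighbour, which can hydrogen-bond the reagent, so iodine should enter ortho to the OH.

**Step 3**
Reactants: 4 4-hydroxybenzaldehyde; 5 prenyl bromide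
Product: 6 4-(3-methylbut-2-enyloxy)benzaldehyde
Conditions: K2CO3, DMF, rt
Reagents that add atoms: none
Why: Williamson ether synthesis; the acidic para-formyl phenoxide should displace the primary allylic bromide by SN2 at oxygen.

**Step 4**
Reactants: 6 4-(3-methylbut-2-enyloxy)benzaldehyde
Product: 7 1-ethynyl-4-(3-methylbut-2-enyloxy)benzene
Conditions: dimethyl (1-diazo-2-oxopropyl)phosphonate, K2CO3, MeOH, 0 °C → rt
Reagents that add atoms: dimethyl (1-diazo-2-oxopropyl)phosphonate, COP(=O)(OC)C(=[N+]=[N-])C(C)=O (its diazo carbon becomes the terminal alkyne carbon)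
Why: Seyferth–Gilbert homologation in the Ohira–Bestmann variant; methanolysis frees the diazomethylphosphonate anion, which olefinates the aldehyde, and loss of N2 with a 1,2-hydrogen shift gives the alkyne under carbonate conditions that leave the prenyl ether alone and keep palladium away from it.

**Step 5**
Reactants: 3 2-iodo-3,5-bis(triisopropylsilyloxy)phenol; 7 1-ethynyl-4-(3-methylbut-2-enyloxy)benzene; 8 carbon monoxide
Product: 11 5,7-bis(triisopropylsilyloxy)-4'-prenyloxyflavone, via ortho-hydroxyaryl ynone 9 (not isolated), via diethylamino enaminone 10 (not isolated)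
Conditions: PdCl2(PPh3)2 (5 mol %), CO (10 bar), Et2NH (solvent), 80 °C, autoclave, no CuI
Reagents that add atoms: diethylamine, CCNCC (held only in 10 and released again on ring closure)
Why: This is a carbonylative Sonogashira coupling followed by amine-mediated annulation, the known palladium route from 2-iodophenols, CO and terminal alkynes to flavones: PdCl2(PPh3)2 is reduced in the flask to zerovalent palladium, which inserts into the C–I bond of 3, migratory insertion of CO gives an aroylpalladium iodide, and alkyne 7, deprotonated by Et2NH, is passed to the metal and reductively eliminated to give ynone 9 (bonds C4a–C4 and C4–C3). Et2NH then adds to the β-carbon of 9 to give enaminone 10, and the ortho phenol oxygen attacks that same carbon and expels the amine, so ring C closes at O1–C2 by an addition–elimination that amounts to a 6-endo-dig closure. No stereocentre is formed. CO must insert before the alkyne is transferred, which is secured by CO pressure, by leaving out the copper co-catalyst and by the electron-rich aryl group, which migrates to CO quickly. The flavone must win over the 5-exo aurone, which the secondary amine secures because C2 is the only electrophilic carbon once 10 has formed. The two ortho substituents shield the acyl carbon from direct attack by Et2NH (aminocarbonylation) while alkyne transfer takes place at the metal, and the moderate temperature should spare the silyl ethers and the trisubstituted allyl aryl ether, which ionises on zerovalent palladium far more slowly than a plain allyl ether.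

**Step 6**
Reactants: 11 5,7-bis(triisopropylsilyloxy)-4'-prenyloxyflavone
Product: 14 3-hydroxy-5,7-bis(triisopropylsilyloxy)-4'-prenyloxyflavone, via 3-lithioflavone 12 (not isolated), via lithium trimethoxyborate 13 (not isolated)
Conditions: LiN(iPr)2 (1.3 equiv), THF, −78 °C; B(OMe)3, −78 → 0 °C; AcOH, 30 % H2O2, 0 °C → rt
Reagents that add atoms: hydrogen peroxide, OO (the oxygen at C3); lithium diisopropylamide, [Li+].CC(C)[N-]C(C)C (lithium of 12 and 13); trimethyl borate, COB(OC)OC (boron and methoxy groups of 13)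
Why: Lithiation–borylation–oxidation; C3–H is the only proton LiN(iPr)2 can remove at −78 °C because the C4 oxygen binds lithium and O1 acidifies the position, 12 is trapped as 13 before it can open ring C by β-elimination, and the boron-to-oxygen 1,2-shift under weakly acidic H2O2 acts on the C–B bond alone, sparing the prenyl alkene that an epoxidising oxidant would attack.

**Step 7**
Reactants: 14 3-hydroxy-5,7-bis(triisopropylsilyloxy)-4'-prenyloxyflavone
Product: 15 3-methoxy-5,7-bis(triisopropylsilyloxy)-4'-prenyloxyflavone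
Conditions: MeI (1.5 equiv), K2CO3 (1.5 equiv), dry acetone, rt → 40 °C
Reagents that add atoms: iodomethane, CI
Why: Williamson-type O-methylation; the acidic 3-enol is the only free hydroxyl, and dry, mild carbonate conditions should leave the hindered aryl silyl ethers in place.

**Step 8**
Reactants: 15 3-methoxy-5,7-bis(triisopropylsilyloxy)-4'-prenyloxyflavone
Product: 16 5,7-dihydroxy-3-methoxy-4'-prenyloxyflavone
Conditions: Bu4NF (2.4 equiv), AcOH (2.4 equiv), THF, 0 °C
Reagents that add atoms: none
Why: Fluoride-induced Si–O cleavage driven by the Si–F bond; the acetic acid buffer protonates the phenoxides as they form, and the prenyl ether, the 3-methyl ether and the pyranone are inert to fluoride.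

**Compound list**
1 | phloroglucinol | Oc1cc(O)cc(O)c1 | starting material
2 | 3,5-bis(triisopropylsilyloxy)phenol | Oc1cc(O[Si](C(C)C)(C(C)C)C(C)C)cc(O[Si](C(C)C)(C(C)C)C(C)C)c1 | intermediate
3 | 2-iodo-3,5-bis(triisopropylsilyloxy)phenol | Oc1cc(O[Si](C(C)C)(C(C)C)C(C)C)cc(O[Si](C(C)C)(C(C)C)C(C)C)c1I | intermediate
4 | 4-hydroxybenzaldehyde | O=Cc1ccc(O)cc1 | starting material
5 | prenyl bromide (1-bromo-3-methylbut-2-ene) | CC(C)=CCBr | starting material
6 | 4-(3-methylbut-2-enyloxy)benzaldehyde | O=Cc1ccc(OCC=C(C)C)cc1 | intermediate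
7 | 1-ethynyl-4-(3-methylbut-2-enyloxy)benzene | C#Cc1ccc(OCC=C(C)C)cc1 | intermediate
8 | carbon monoxide | [C-]#[O+] | starting material
9 | 1-[2-hydroxy-4,6-bis(triisopropylsilyloxy)phenyl]-3-[4-(3-methylbut-2-enyloxy)phenyl]prop-2-yn-1-one | O=C(C#Cc1ccc(OCC=C(C)C)cc1)c1c(O)cc(O[Si](C(C)C)(C(C)C)C(C)C)cc1O[Si](C(C)C)(C(C)C)C(C)C | intermediate (not isolated)
10 | (E)-3-(diethylamino)-1-[2-hydroxy-4,6-bis(triisopropylsilyloxy)phenyl]-3-[4-(3-methylbut-2-enyloxy)phenyl]prop-2-en-1-one | CCN(CC)/C(=C/C(=O)c1c(O)cc(O[Si](C(C)C)(C(C)C)C(C)C)cc1O[Si](C(C)C)(C(C)C)C(C)C)c1ccc(OCC=C(C)C)cc1 | intermediate (not isolated)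
11 | 5,7-bis(triisopropylsilyloxy)-4'-prenyloxyflavone | O=c1cc(-c2ccc(OCC=C(C)C)cc2)oc2cc(O[Si](C(C)C)(C(C)C)C(C)C)cc(O[Si](C(C)C)(C(C)C)C(C)C)c12 | intermediate
12 | 3-lithio-5,7-bis(triisopropylsilyloxy)-4'-prenyloxyflavone | [Li]c1c(-c2ccc(OCC=C(C)C)cc2)oc2cc(O[Si](C(C)C)(C(C)C)C(C)C)cc(O[Si](C(C)C)(C(C)C)C(C)C)c2c1=O | intermediate (not isolated)
13 | lithium trimethoxy[5,7-bis(triisopropylsilyloxy)-4'-prenyloxyflavon-3-yl]borate | [Li+].CO[B-](OC)(OC)c1c(-c2ccc(OCC=C(C)C)cc2)oc2cc(O[Si](C(C)C)(C(C)C)C(C)C)cc(O[Si](C(C)C)(C(C)C)C(C)C)c2c1=O | intermediate (not isolated)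
14 | 3-hydroxy-5,7-bis(triisopropylsilyloxy)-4'-prenyloxyflavone | O=c1c(O)c(-c2ccc(OCC=C(C)C)cc2)oc2cc(O[Si](C(C)C)(C(C)C)C(C)C)cc(O[Si](C(C)C)(C(C)C)C(C)C)c12 | intermediate
15 | 3-methoxy-5,7-bis(triisopropylsilyloxy)-4'-prenyloxyflavone | COc1c(-c2ccc(OCC=C(C)C)cc2)oc2cc(O[Si](C(C)C)(C(C)C)C(C)C)cc(O[Si](C(C)C)(C(C)C)C(C)C)c2c1=O | intermediate
16 | 5,7-dihydroxy-3-methoxy-4'-prenyloxyflavone | COc1c(-c2ccc(OCC=C(C)C)cc2)oc2cc(O)cc(O)c2c1=O | target

**Total step count:** 8
**Longest linear sequence:** 6 steps (1, 2, 5, 6, 7, 8, from phloroglucinol)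

**Steps most likely to fail**

**Step 5.**
- What may go wrong: insertion at the hindered, electron-rich iodide may be slow, which would lead to reductive loss of iodine.
- The alkyne may couple before CO inserts, followed by benzofuran closure.
- Et2NH may capture the aroylpalladium species.
- Palladium may ionise the prenyl ether, or a silyl group may be lost in the hot amine.
- The fallback builds the ynone without palladium or CO. It sets out from 2 and 7 and comes back at 9, which is then isolated.
- Phenol 2 is formylated exclusively ortho to the free hydroxyl (MgCl2, Et3N, paraformaldehyde, MeCN, reflux; Casnati–Skattebøl formylation). This gives 2-hydroxy-4,6-bis(triisopropylsilyloxy)benzaldehyde F1 and also makes the iodination unnecessary.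
- Alkyne 7 is deprotonated (n-BuLi, THF, −78 °C) to lithium [4-(3-methylbut-2-enyloxy)phenyl]acetylide F2.
- More than two equivalents of F2 are used. The first takes the phenol proton of F1 and the second adds to the aldehyde, giving the racemic propargylic alcohol 1-[2-hydroxy-4,6-bis(triisopropylsilyloxy)phenyl]-3-[4-(3-methylbut-2-enyloxy)phenyl]prop-2-yn-1-ol F3.
- MnO2 in CH2Cl2 oxidises the doubly activated alcohol to 9. Et2NH in THF at rt to 40 °C should then carry 9 through 10 to 11.

**Step 6.**
- What may go wrong: deprotonation may be incomplete, or ring C may open by β-elimination of the 3-lithio species.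
- The boronate may lose boron to protonation in the acidic oxidation medium, or the prenyl alkene may slowly oxidise.
- The fallback swaps deprotonation for electrophilic epoxidation of C2=C3 and attaches the prenyl group only afterwards. It sets out from 3, 8 and commercial 1-(benzyloxy)-4-ethynylbenzene and comes back at 15.
- Under the conditions of step 5 the reaction should pass through 3-(4-benzyloxyphenyl)-1-[2-hydroxy-4,6-bis(triisopropylsilyloxy)phenyl]prop-2-yn-1-one F4 and its diethylamine adduct (E)-3-(4-benzyloxyphenyl)-3-(diethylamino)-1-[2-hydroxy-4,6-bis(triisopropylsilyloxy)phenyl]prop-2-en-1-one F5. The product is 4'-benzyloxy-5,7-bis(triisopropylsilyloxy)flavone F6.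
- With no isolated alkene left in the molecule, dimethyldioxirane (acetone/CH2Cl2, 0 °C) can epoxidise C2=C3 to the racemic 4'-benzyloxy-2,3-epoxy-5,7-bis(triisopropylsilyloxy)flavanone F7.
- A trace of p-TsOH opens F7 to 4'-benzyloxy-3-hydroxy-5,7-bis(triisopropylsilyloxy)flavone F8.
- MeI/K2CO3 in acetone gives 4'-benzyloxy-3-methoxy-5,7-bis(triisopropylsilyloxy)flavone F9.
- Hydrogenolysis (H2, Pd/C, EtOAc) frees 4'-hydroxy-3-methoxy-5,7-bis(triisopropylsilyloxy)flavone F10.
- Alkylation of F10 with prenyl bromide 5 (K2CO3, acetone, rt) gives 15.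

**Step 2.**
- What may go wrong: site selectivity between C2 and C4 may be poor, because para activation by the free hydroxyl competes with steric shielding.
- A second iodination may occur at C6, or iodine may be lost again if acid builds up.
- The fallback reverses the order so that iodination has only one possible site. It sets out from 1 and comes back at 3.
- The three CH positions of phloroglucinol are equivalent, so I2/NaHCO3 in THF/H2O at 0 °C can give only 2-iodobenzene-1,3,5-triol F11.
- iPr3SiCl (2 equiv) with imidazole in DMF at 0 °C should silylate the unhindered hydroxyl para to iodine first. It should then take one of the two equivalent hydroxyls next to iodine, which gives 3.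

**Further compounds**
F1 | step 5 | 2-hydroxy-4,6-bis(triisopropylsilyloxy)benzaldehyde | O=Cc1c(O)cc(O[Si](C(C)C)(C(C)C)C(C)C)cc1O[Si](C(C)C)(C(C)C)C(C)C
F2 | step 5 | lithium [4-(3-methylbut-2-enyloxy)phenyl]acetylide | [Li]C#Cc1ccc(OCC=C(C)C)cc1
F3 | step 5 | 1-[2-hydroxy-4,6-bis(triisopropylsilyloxy)phenyl]-3-[4-(3-methylbut-2-enyloxy)phenyl]prop-2-yn-1-ol (racemic; the centre is erased on oxidation) | OC(C#Cc1ccc(OCC=C(C)C)cc1)c1c(O)cc(O[Si](C(C)C)(C(C)C)C(C)C)cc1O[Si](C(C)C)(C(C)C)C(C)C
F4 | step 6 | 3-(4-benzyloxyphenyl)-1-[2-hydroxy-4,6-bis(triisopropylsilyloxy)phenyl]prop-2-yn-1-one | O=C(C#Cc1ccc(OCc2ccccc2)cc1)c1c(O)cc(O[Si](C(C)C)(C(C)C)C(C)C)cc1O[Si](C(C)C)(C(C)C)C(C)C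
F5 | step 6 | (E)-3-(4-benzyloxyphenyl)-3-(diethylamino)-1-[2-hydroxy-4,6-bis(triisopropylsilyloxy)phenyl]prop-2-en-1-one | CCN(CC)/C(=C/C(=O)c1c(O)cc(O[Si](C(C)C)(C(C)C)C(C)C)cc1O[Si](C(C)C)(C(C)C)C(C)C)c1ccc(OCc2ccccc2)cc1
F6 | step 6 | 4'-benzyloxy-5,7-bis(triisopropylsilyloxy)flavone | O=c1cc(-c2ccc(OCc3ccccc3)cc2)oc2cc(O[Si](C(C)C)(C(C)C)C(C)C)cc(O[Si](C(C)C)(C(C)C)C(C)C)c12
F7 | step 6 | 4'-benzyloxy-2,3-epoxy-5,7-bis(triisopropylsilyloxy)flavanone (racemic, one enantiomer drawn) | O=C1[C@H]2O[C@@]2(c2ccc(OCc3ccccc3)cc2)Oc2cc(O[Si](C(C)C)(C(C)C)C(C)C)cc(O[Si](C(C)C)(C(C)C)C(C)C)c12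
F8 | step 6 | 4'-benzyloxy-3-hydroxy-5,7-bis(triisopropylsilyloxy)flavone | O=c1c(O)c(-c2ccc(OCc3ccccc3)cc2)oc2cc(O[Si](C(C)C)(C(C)C)C(C)C)cc(O[Si](C(C)C)(C(C)C)C(C)C)c12
F9 | step 6 | 4'-benzyloxy-3-methoxy-5,7-bis(triisopropylsilyloxy)flavone | COc1c(-c2ccc(OCc3ccccc3)cc2)oc2cc(O[Si](C(C)C)(C(C)C)C(C)C)cc(O[Si](C(C)C)(C(C)C)C(C)C)c2c1=O
F10 | step 6 | 4'-hydroxy-3-methoxy-5,7-bis(triisopropylsilyloxy)flavone | COc1c(-c2ccc(O)cc2)oc2cc(O[Si](C(C)C)(C(C)C)C(C)C)cc(O[Si](C(C)C)(C(C)C)C(C)C)c2c1=O
F11 | step 2 | 2-iodobenzene-1,3,5-triol | Oc1cc(O)c(I)c(O)c1
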